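**Plan**

Labdane numbering is used throughout: ring A = C1–C5 and C10; ring B = C5–C10; C17 = CH2 on C8; C18 (methyl) and C19 (ester) on C4; C20 on C10; C11–C12 side chain; C13–C16 butenolide; β = the face of C20.
Retrosynthesis, in order: C20 aldehyde from a C20 silyl ether; cut C12–C13 (B-alkyl cross-coupling of a C11=C12 vinyl group with a bromobutenolide); vinyl group from a lactone carbonyl at C11; 8(17)-ene/9-H from a conjugated 8(9)-ene lactone; 5-H from a 5(6)-ene; then ring B is cut at C7–C8 and C9–C10 together; then the C20–O ester; then C5–C6 and C10–C20, back to a ring A keto ester.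
Forward: ring A with quaternary C4 first, then the 2-vinylcyclohexene diene, then one intramolecular Diels–Alder step that closes ring B and a temporary γ-lactone, then trans ring fusion, exocyclic methylene, side chain with the intact butenolide ring, and last the aldehyde.
Enabling feature: C10 carries the one-carbon unit C20 cis to C11 on C9, so a C20–O–C11(=O) ester (the five-membered ring C9–C10–C20–O–C11) can hold a C8≡C9 but-2-ynoate under the C7=C6–C5=C10 diene; the 8(17)-ene with 9-H is the deconjugated form of the adduct's C8=C9 enoate.
Stereochemistry: C4 from a bought D-valine auxiliary; C10 relayed from C4 in the cycloaddition; C5 by α-face hydrogenation; C9 by convex-face protonation of the lactone dienolate.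

Key step: step 7

Assumption: in step 2 the D-valine auxiliary under the toluene–HMPA protocol is taken to deliver the (S)-keto ester; if the sense were the reverse, the L-valine ester would be used with no other change.

**Route**

Step 1
Reactants: 1 methyl 2-oxocyclohexane-1-carboxylate; 2 tert-butyl D-valinate
Product: 3 methyl 2-{[(2R)-1-tert-butoxy-3-methyl-1-oxobutan-2-yl]amino}cyclohex-1-ene-1-carboxylate
Conditions: BF3·OEt2 (cat.), PhMe, reflux, Dean–Stark
Reagents that add atoms: none
Why: Acid-catalysed condensation of a β-keto ester with a primary amine gives the hydrogen-bonded enamino ester, which places the bought valine stereocenter next to nitrogen; no new stereocenter is formed.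

Step 2
Reactants: 3 enamino ester
Product: 5 methyl (1S)-1-methyl-2-oxocyclohexane-1-carboxylate, via methylated imine 4 (not isolated)
Conditions: LiN(i-Pr)2, PhMe, −78 °C; HMPA (1 equiv); MeI, −78 → −20 °C; then 1 M HCl (aq), rt
Reagents that add atoms: iodomethane (CI); water (O)
Why: Alkylation of a chiral lithio-enamine (aza-enolate), in which lithium is held by the nitrogen and the valine ester carbonyl and HMPA fills the last site, so that the D-valine stereocenter, fixed in this HMPA-bound chelate, should steer iodomethane to the Re face and set quaternary C4 as S before hydrolysis releases the ketone and the auxiliary.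

Step 3
Reactants: 5 (S)-keto ester
Product: 6 methyl (1R)-2-bromo-3-formyl-1-methylcyclohex-2-ene-1-carboxylate
Conditions: PBr3, DMF, CHCl3, 0 → 60 °C; then aq. NaOAc
Reagents that add atoms: phosphorus tribromide (BrP(Br)Br); N,N-dimethylformamide (CN(C)C=O); water (O)
Why: Vilsmeier–Haack–Arnold bromoformylation; the ketone can enolise only toward C10 because C4 is quaternary, so C10 is formylated and bromide replaces the activated oxygen at C5, with C4 untouched (the descriptor changes only by priority).

Step 4
Reactants: 6 bromo enal
Product: 7 methyl (1S)-2-ethenyl-3-formyl-1-methylcyclohex-2-ene-1-carboxylate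
Conditions: tributyl(ethenyl)stannane, Pd(PPh3)4 (5 mol %), PhMe, 90 °C
Reagents that add atoms: tributyl(ethenyl)stannane (C=C[Sn](CCCC)(CCCC)CCCC)
Why: Stille coupling of the activated β-bromo enal installs C6=C7 under neutral conditions that spare the aldehyde and the ester.

Step 5
Reactants: 7 dienal
Product: 8 methyl (1S)-2-ethenyl-3-(hydroxymethyl)-1-methylcyclohex-2-ene-1-carboxylate
Conditions: NaBH4, CeCl3·7H2O, MeOH, −20 °C
Reagents that add atoms: none
Why: Luche 1,2-reduction gives the allylic alcohol at C20 without conjugate reduction and leaves the hindered ester intact.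

Step 6
Reactants: 8 dienyl alcohol; 9 but-2-ynoic acid
Product: 10 [(3S)-2-ethenyl-3-(methoxycarbonyl)-3-methylcyclohex-1-en-1-yl]methyl but-2-ynoate
Conditions: DCC, DMAP (5 mol %), CH2Cl2, −20 → 0 °C
Reagents that add atoms: none
Why: Steglich esterification of the primary alcohol attaches the dienophile; cold, low-DMAP conditions limit alkynoate-to-allenoate isomerisation.

Step 7
Reactants: 10 dienyl but-2-ynoate
Product: 11 tricyclic 5,8-diene 11,20-lactone (4α-methyl; 4β-methoxycarbonyl; C20 on the β face)
Conditions: PhMe (0.01 M), BHT (cat.), 170 °C, sealed tube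
Reagents that add atoms: none
Why: Thermal intramolecular Diels–Alder reaction: the tethered but-2-ynoate adds suprafacially across the termini C7 and C10 of the s-cis 2-vinylcyclohexene diene in one concerted, asynchronous [4+2] step, C8 bonding to C7 and C9 to C10. The closest known reaction type is the cycloaddition of ester-tethered alkynoates to 1-vinylcyclohexenes, which builds ring B of drimane and labdane skeletons together with the angular quaternary carbon. Ring B (a cyclohexa-1,4-diene) closes by the [4+2] mode itself, and the five-membered lactone closes as the three-atom tether C20–O–C11 is drawn across the new C9–C10 bond, which fixes the regiochemistry and keeps C20 and C11 cis. The only new stereocenter, C10, is controlled by C4: the dienophile should add to the diene face anti to the pseudoaxial methoxycarbonyl group (the face of the C4 methyl), so that C20 ends on the face of the C19 ester. The step needs this facial selectivity and a rate above that of the 1,5-hydrogen shift from C20 to C7; the conformational bias of the geminal methyl/ester pair and the activated, sterically slim alkyne are what should secure them, and the facial bias is the least certain point of the route.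

Step 8
Reactants: 11 diene lactone
Product: 12 trans-fused 8(9)-ene 11,20-lactone (5α-H)
Conditions: H2 (3 atm), Pd on carbon (Pd/C, 10 wt %), EtOAc, rt
Reagents that add atoms: none
Why: Heterogeneous hydrogenation takes the isolated trisubstituted C5=C6 alkene and spares the tetrasubstituted conjugated C8=C9 alkene; hydrogen should add from the α face because the β face carries the axial C19 ester and the C20–O bridge, which sets the trans ring fusion.

Step 9
Reactants: 12 conjugated lactone
Product: 14 cis-fused 8(17)-ene 11,20-lactone (9α-H), via lithium dienolate 13 (not isolated)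
Conditions: LiN(i-Pr)2, THF–HMPA, −78 °C; then AcOH, −78 °C
Reagents that add atoms: none
Why: Deconjugative protonation of an α-alkylidene lactone: the amide base bound to the carbonyl oxygen removes a proton from C17, the γ-carbon cis to the carbonyl, and kinetic protonation of the extended enolate at C9 from the convex α face gives the exocyclic alkene and the cis-fused lactone.

Step 10
Reactants: 14 deconjugated lactone
Product: 15 lactol (C11 hemiacetal; mixture of anomers)
Conditions: i-Bu2AlH (1.1 equiv), CH2Cl2, −78 °C; then aq. sodium potassium tartrate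
Reagents that add atoms: none
Why: Half-reduction of a γ-lactone at −78 °C stops at the lactol, the neopentyl axial C19 ester being much slower; C9 is not at risk under these non-basic conditions.

Step 11
Reactants: 15 lactol
Product: 17 C11=C12 vinyl compound with C20 as its triethylsilyl ether, via potassium alkoxide 16 (not isolated)
Conditions: Ph3PCH3Br, KN(SiMe3)2, THF, −78 → −10 °C; then Et3SiCl, −78 → 0 °C
Reagents that add atoms: methyltriphenylphosphonium bromide (C[P+](c1ccccc1)(c1ccccc1)c1ccccc1.[Br-]); chlorotriethylsilane (CC[Si](Cl)(CC)CC)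
Why: Wittig methylenation of the lactol through its open hydroxy-aldehyde form gives the vinyl group, and the liberated C20 alkoxide is capped in the same flask so that it cannot attack the syn-axial C19 ester; low temperature should keep C9, here α to an aldehyde, from epimerising.

Step 12
Reactants: 17 vinyl silyl ether; 18 3-bromofuran-2(5H)-one
Product: 20 C20 triethylsilyl ether of the 20-hydroxy butenolide, via B-alkyl-9-BBN borane 19 (not isolated)
Conditions: 9-BBN-H, THF, 0 °C → rt; then 18, PdCl2(dppf)·CH2Cl2 (5 mol %), AsPh3 (5 mol %), K3PO4 (3 M aq.), DMF, rt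
Reagents that add atoms: none
Why: 9-BBN-H should hydroborate the monosubstituted vinyl group at C12 ahead of the hindered 1,1-disubstituted 8(17)-alkene, and B-alkyl Suzuki–Miyaura coupling with the α-bromobutenolide forms C12–C13 under mild base.

Step 13
Reactants: 20 silyl ether
Product: 21 methyl (1S,4aS,5S,8aR)-4a-formyl-1-methyl-6-methylidene-5-[2-(2-oxo-2,5-dihydrofuran-3-yl)ethyl]decahydronaphthalene-1-carboxylate (target)
Conditions: (COCl)2, DMSO, CH2Cl2, −78 → −30 °C; Et3N, → 0 °C
Reagents that add atoms: none
Why: Swern conditions convert a primary triethylsilyl ether directly into the aldehyde, so the C20 alcohol is never free next to the C19 ester; quaternary C10 cannot epimerise.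

**Compound list**

1 | methyl 2-oxocyclohexane-1-carboxylate | COC(=O)C1CCCCC1=O | starting material
2 | tert-butyl D-valinate | CC(C)[C@@H](N)C(=O)OC(C)(C)C | starting material
3 | methyl 2-{[(2R)-1-tert-butoxy-3-methyl-1-oxobutan-2-yl]amino}cyclohex-1-ene-1-carboxylate | COC(=O)C1=C(N[C@H](C(C)C)C(=O)OC(C)(C)C)CCCC1 | intermediate
4 | methyl (1S)-1-methyl-2-{[(2R)-1-tert-butoxy-3-methyl-1-oxobutan-2-yl]imino}cyclohexane-1-carboxylate | COC(=O)[C@@]1(C)CCCCC1=N[C@H](C(C)C)C(=O)OC(C)(C)C | intermediate
5 | methyl (1S)-1-methyl-2-oxocyclohexane-1-carboxylate | O=C1CCCC[C@]1(C)C(=O)OC | intermediate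
6 | methyl (1R)-2-bromo-3-formyl-1-methylcyclohex-2-ene-1-carboxylate | BrC1=C(C=O)CCC[C@]1(C)C(=O)OC | intermediate
7 | methyl (1S)-2-ethenyl-3-formyl-1-methylcyclohex-2-ene-1-carboxylate | C=CC1=C(C=O)CCC[C@]1(C)C(=O)OC | intermediate
8 | methyl (1S)-2-ethenyl-3-(hydroxymethyl)-1-methylcyclohex-2-ene-1-carboxylate | C=CC1=C(CO)CCC[C@]1(C)C(=O)OC | intermediate
9 | but-2-ynoic acid | CC#CC(=O)O | starting material
10 | [(3S)-2-ethenyl-3-(methoxycarbonyl)-3-methylcyclohex-1-en-1-yl]methyl but-2-ynoate | C=CC1=C(COC(=O)C#CC)CCC[C@]1(C)C(=O)OC | intermediate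
11 | tricyclic 5,8-diene 11,20-lactone (C17 methyl on C8; 4α-methyl, 4β-methoxycarbonyl, C20 β) | CC1=C2C(=O)OC[C@@]23CCC[C@](C)(C(=O)OC)C3=CC1 | intermediate
12 | trans-fused 8(9)-ene 11,20-lactone (5α-H) | CC1=C2C(=O)OC[C@@]23CCC[C@](C)(C(=O)OC)[C@@H]3CC1 | intermediate
13 | lithium dienolate of 12 (C11 enolate, exocyclic C8=C17) | [Li+].C=C1CC[C@@H]2[C@@]3(CCC[C@]2(C)C(=O)OC)COC([O-])=C13 | intermediate
14 | cis-fused 8(17)-ene 11,20-lactone (5α-H, 9α-H) | C=C1CC[C@@H]2[C@@]3(CCC[C@]2(C)C(=O)OC)COC(=O)[C@@H]13 | intermediate
15 | lactol of 14 (C11 hemiacetal, anomer mixture) | C=C1CC[C@@H]2[C@@]3(CCC[C@]2(C)C(=O)OC)COC(O)[C@@H]13 | intermediate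
16 | potassium C20 alkoxide of the 9-vinyl 8(17)-ene methyl ester | [K+].C=C1CC[C@@H]2[C@](C[O-])(CCC[C@]2(C)C(=O)OC)[C@H]1C=C | intermediate
17 | 9-vinyl 8(17)-ene methyl ester, C20 triethylsilyl ether | C=C1CC[C@@H]2[C@](CO[Si](CC)(CC)CC)(CCC[C@]2(C)C(=O)OC)[C@H]1C=C | intermediate
18 | 3-bromofuran-2(5H)-one | O=C1OCC=C1Br | starting material
19 | C12 B-alkyl-9-borabicyclo[3.3.1]nonane derived from 17 | C=C1CC[C@@H]2[C@](CO[Si](CC)(CC)CC)(CCC[C@]2(C)C(=O)OC)[C@H]1CCB1C2CCCC1CCC2 | intermediate
20 | C20 triethylsilyl ether of the 20-hydroxy analogue of the target | C=C1CC[C@@H]2[C@](CO[Si](CC)(CC)CC)(CCC[C@]2(C)C(=O)OC)[C@H]1CCC1=CCOC1=O | intermediate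
21 | methyl (1S,4aS,5S,8aR)-4a-formyl-1-methyl-6-methylidene-5-[2-(2-oxo-2,5-dihydrofuran-3-yl)ethyl]decahydronaphthalene-1-carboxylate | C=C1CC[C@@H]2[C@](C=O)(CCC[C@]2(C)C(=O)OC)[C@H]1CCC1=CCOC1=O | target

**Count and risks**

Total step count: 13. Longest linear sequence: 13 steps (1 to 21).

Step 7. What may go wrong: poor discrimination between the two diene faces at 170 °C (methyl and ester on C4 are similar in size), and 1,5-hydrogen shift or polymerisation outrunning the cycloaddition. Fallback: from 8, esterification with 3-(4-methylbenzenesulfonyl)prop-2-ynoic acid (DCC, CH2Cl2, −20 °C) should give the sulfonyl ynoate F1. This far more reactive dienophile should cyclise at ambient temperature (PhMe, 25 °C) to the 8-sulfonyl adduct F2, where the lower temperature should also sharpen the facial bias. LiCuMe2 (Et2O, −78 °C) then exchanges the sulfonyl group for methyl by conjugate addition–elimination and returns to 11.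

Step 11. What may go wrong: epimerisation at C9 or conjugation of the β,γ-unsaturated aldehyde under the basic ylide, and lactonisation of the C20 alkoxide onto the C19 ester before it is silylated. Fallback: from 14, aminolysis with N,O-dimethylhydroxylamine hydrochloride and i-PrMgCl (THF, −20 °C) with silylation of the magnesium alkoxide in the same flask (Et3SiCl) should give the Weinreb amide silyl ether F3. Reduction with i-Bu2AlH (THF, −78 °C) gives the aldehyde F4, and non-basic methylenation (CH2I2, Zn, TiCl4, THF, 0 °C) returns to 17.

Step 12. What may go wrong: slow alkyl transfer from boron and base-induced decomposition of the bromobutenolide before coupling. Fallback: from 17, the same borane 19 is coupled instead with the more robust prop-2-enyl 2-bromoprop-2-enoate (PdCl2(dppf)·CH2Cl2, K3PO4, DMF) to give the allyl α-alkylacrylate F5. Ring-closing metathesis with the second-generation Grubbs catalyst (CH2Cl2, 40 °C) then builds the butenolide ring and returns to 20.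

**Further compounds**

F1 | step 7 | [(3S)-2-ethenyl-3-(methoxycarbonyl)-3-methylcyclohex-1-en-1-yl]methyl 3-(4-methylbenzenesulfonyl)prop-2-ynoate | C=CC1=C(COC(=O)C#CS(=O)(=O)c2ccc(C)cc2)CCC[C@]1(C)C(=O)OC
F2 | step 7 | analogue of 11 with a 4-methylbenzenesulfonyl group on C8 in place of the C17 methyl | Cc1ccc(cc1)S(=O)(=O)C1=C2C(=O)OC[C@@]23CCC[C@](C)(C(=O)OC)C3=CC1
F3 | step 11 | C11 N-methoxy-N-methylamide of the opened lactone 14, C20 triethylsilyl ether | C=C1CC[C@@H]2[C@](CO[Si](CC)(CC)CC)(CCC[C@]2(C)C(=O)OC)[C@H]1C(=O)N(C)OC
F4 | step 11 | C11 aldehyde, C20 triethylsilyl ether | C=C1CC[C@@H]2[C@](CO[Si](CC)(CC)CC)(CCC[C@]2(C)C(=O)OC)[C@H]1C=O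
F5 | step 12 | prop-2-enyl 2-methylidene-4-substituted butanoate (C12–C13 coupled acrylate), C20 triethylsilyl ether | C=C1CC[C@@H]2[C@](CO[Si](CC)(CC)CC)(CCC[C@]2(C)C(=O)OC)[C@H]1CCC(=C)C(=O)OCC=C
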